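I began at the tail.

You asked for a quick number on the dusk flask and sent your forecast with it, so here is my reply.

- dusk: D 0.80 M; Q 1.6 M; L 4 mM; temperature 35 °C; the very flask that is asked about, followed so far
- flask: D 0.80 M; Q 1.60 M; L 4.0 mM; temperature 35 °C; time 8.0 d

dusk run (percent of the D charged)

| time / d | G / % |
|---|---|
| 0.417 | 11 |
| 1.25 | 32 |
| 2.50 | 37 |
| 3.00 | 35 |
| 5.00 | 32 |
| 6.00 | 30 |
| 8.00 | 26 |

(readings scatter by 2 percentage points)

- G that was removed still counts
- the analysis behind the earlier runs scatters by 2 percentage points, standard deviation
- the earlier runs do not show what temperature does; that part of a forecast is a guess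
- additions bring no volume worth counting

- Thursday's: change nothing and wait 4.0 d more
- Friday's: at 8.0 d add L, 100% of the amount charged, then wait 4.0 d
- Monday's: at 8.0 d add Q, 50.0% of the amount charged, then wait 4.0 d
- Wednesday's: at 8.0 d take out 90% of the G then present, then wait 4.0 d
- Sunday's: at 8.0 d raise the temperature by 25 K, then wait 4.0 d

- G, in percent of the D first charged, at 8.0 d
- what to do for the largest gain in G; "none" if nothing gains more than 2 percentage points (Thursday's / Friday's / Monday's / Wednesday's / Sunday's / none)
- G present, with what was taken out counted in, in percent of the D first charged, after Wednesday's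
- G present, with what was taken out counted in, in percent of the D first charged, after Sunday's

1. My quick number for G was the last reading of the dusk flask, 26% at 8.00 d, give or take 2 percentage points.

2. From 32% at 5.00 d to that last reading, G fell with an apparent first-order constant λ of 0.0692 d⁻¹. That gave τ = 10.0 d, the tail half-life, which I defined as the time G needed to halve if the late fall was a one-way loss. It was a reading and carried the scatter of both ends.

3. I compared rates at one moment. At the peak reading of 37%, loss at λ stood to the first slope, 11% in 0.417 d, as ρ = 0.0971, so, if the loss ran at λ there, the making had faded by the peak.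

4. I doubted that Q did this. Q was charged at twice the D, and the peak G needed 0.296 M of it at one Q per G, less than the 1.60 M charged, so I did not call Q the limiting reagent. By τ, I reckoned the cost of waiting at 6.3 points, so I leaned to Wednesday's and left temperature a guess.

5. The forecast gave 26%, Monday's, 25.5% after Wednesday's and 8% after Sunday's, on the ground that “a sharp kink suggests a reagent ran out, most likely Q”. We parted over Q.

6. The flask gave 26.0% with Q at 51.3% of its charge. Best was Sunday's, changing G by 48 points to 73.9%. Wednesday's changed it by 16 points to 41.7%, and Monday's by −1.3 points.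

    D + L ⇌ L + J (K = 0.510, k = 8.30 M⁻¹ h⁻¹, Ea = 68.0 kJ mol⁻¹, ΔH = −89.0 kJ mol⁻¹)
    Q + L + J → L + G (k = 29.8 M⁻² h⁻¹, Ea = 50.0 kJ mol⁻¹)
    G ⇌ E (K = 3.10, k = 0.0257 h⁻¹, Ea = 103 kJ mol⁻¹, ΔH = −75.0 kJ mol⁻¹)
    (constants at 35 °C)

In this flask the relaxation half-life of G and E by G ⇌ E alone, both ways together, was 0.850 d, far shorter than τ = 10.0 d and short against 8.0 d, and at 8.00 d E stood at 71.5% beside G at 26.0%, a ratio of 2.75 against that step's constant of 3.1. Run on as a one-way loss with τ, G in the flask left until 80.0 d came to 0.177%, and that flask held 24.4%.

All runs are calculated for substances that don't exist; scatter was added.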